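**Plan**

- Numbering: lactone O1, C2 (carbonyl), C3, C4 (carbinol), C5, C6; side chain C7–C18 with the E alkene at C16=C17 and phenyl on C18. C4 and C6 are both C(O)(CH3)(CH2)2 centres, so an open C2–C8 chain with an ester at each end and a hydroxyl on C4 and C6 is a meso compound. This lets one catalytic ring closure set both centres.
- Retrosynthetic cuts, in order: C8–C9 (sp3–sp3 coupling), C17–C18 (alkenyl–benzyl coupling), O1–C2 (lactone C–O, the key cut), then the two carbinol–methylene C–C bonds of the meso chain (acetate aldol addition, Barbier allylation).
- Forward: the meso C2–C8 diol diester is built first, the only ring is closed by O1–C2 lactonisation, the spare ester arm becomes a C8 iodide, and the separately made C9–C18 bromide is joined last.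
- Stereochemistry: the relative configuration at C4/C6 is that of the meso precursor; the absolute configuration of both centres comes from a chiral phosphoric acid choosing one of two enantiotopic hydroxyl/ester pairs; the E alkene comes from syn hydrozirconation of a terminal alkyne.

Key step: step 4

Assumption: which enantiomer of the phosphoric acid selects the required hydroxyl/ester pair of 7 cannot be predicted with confidence; whichever one delivers 8 as drawn is taken, as judged from a first run.

**Route**

Step 1
Reactants: 1 tert-butyl acetoacetate; 2 allyl bromide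
Product: 3 racemic tert-butyl 3-hydroxy-3-methylhex-5-enoate
Conditions: In powder (1 equiv), 2 (1.5 equiv), THF/H2O (1:1), rt
Reagents that add atoms: none
Why: Barbier allylation in water: the allylindium species made in situ adds to the ketone carbonyl faster than it is protonated by the acidic methylene group and does not touch the tert-butyl ester; the carbinol centre forms as a racemate, which suffices because it is later paired with a second centre in a meso compound.

Step 2
Reactants: 3 racemic tert-butyl 3-hydroxy-3-methylhex-5-enoate
Product: 4 racemic tert-butyl 3-hydroxy-3-methyl-5-oxohexanoate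
Conditions: PdCl2 (10 mol %), CuCl (20 mol %), O2 (1 atm), DMF/H2O (7:1), rt
Reagents that add atoms: water, O (source of the ketone oxygen; O2, O=O, is the terminal oxidant)
Why: Tsuji–Wacker oxidation: Markovnikov hydroxypalladation of the terminal alkene by water and β-hydride elimination give the methyl ketone under nearly neutral conditions that leave the tertiary alcohol and the tert-butyl ester untouched; no stereocentre is formed.

Step 3
Reactants: 4 racemic tert-butyl 3-hydroxy-3-methyl-5-oxohexanoate; 5 tert-butyl acetate
Product: 7 di-tert-butyl (3R,5S)-3,5-dihydroxy-3,5-dimethylheptanedioate (meso), via lithium 1-tert-butoxyethenolate 6 (not isolated)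
Conditions: 5 (3.3 equiv), LiN(iPr)2 (3.2 equiv), THF, −78 °C; then 4, −78 °C; aq. NH4Cl at −78 °C; chromatography on silica
Reagents that add atoms: none
Why: Aldol addition of a lithium ester enolate to a methyl ketone: one equivalent of 6 deprotonates the hydroxyl of 4 and the excess adds to the ketone at −78 °C before the alkoxide can fragment by retro-aldol cleavage; the new carbinol centre forms under little control from the existing one (methyl against CH2CO2tBu), so both diastereomers are expected and the meso isomer 7 is isolated by chromatography, the racemic isomer being discarded.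

Step 4
Reactants: 7 di-tert-butyl (3R,5S)-3,5-dihydroxy-3,5-dimethylheptanedioate (meso)
Product: 8 tert-butyl 2-[(2S,4R)-4-hydroxy-2,4-dimethyl-6-oxooxan-2-yl]acetate
Conditions: 3,3'-bis(2,4,6-triisopropylphenyl)-1,1'-binaphthyl-2,2'-diyl hydrogen phosphate (10 mol %; catalyst enantiomer chosen for the (2S,4R) product), toluene, 40 °C
Reagents that add atoms: none
Why: Proposed new method: the phosphoric acid is expected to act bifunctionally, its P=O accepting a hydrogen bond from one tertiary hydroxyl while its P–OH activates the carbonyl of the tert-butyl ester 1,5 to that hydroxyl, so that the alcohol adds to the carbonyl and the tetrahedral intermediate collapses with loss of tert-butanol; the closest known reaction type is the phosphoric-acid-catalysed desymmetrising lactonisation of prochiral hydroxy di-tert-butyl esters, which has not been shown on a meso diol diester with tertiary hydroxyls. The single ring closes by 6-exo-trig attack of the C5 oxygen of 7 on C1, which forms the O1–C2 bond of the lactone. No bond to either carbinol carbon is made or broken: the (5S)-hydroxyl/C1-ester pair and the (3R)-hydroxyl/C7-ester pair are enantiotopic, so the chiral pocket of the catalyst, by choosing the former, fixes the absolute configuration of both centres at once as (2S,4R), while their relative configuration is already present in the meso substrate. The step needs enantiotopic group selectivity and mono-lactonisation; the bulky tert-butyl esters keep uncatalysed closure slow, and in 8 the remaining hydroxyl and the acetate arm lie trans across the ring, so a second lactone cannot form. Any residual racemic diol diester would pass through a cis mono-lactone to a C2-symmetric bis-lactone without a tert-butyl group, which is removed by chromatography.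

Step 5
Reactants: 8 tert-butyl 2-[(2S,4R)-4-hydroxy-2,4-dimethyl-6-oxooxan-2-yl]acetate
Product: 9 2-[(2S,4R)-4-hydroxy-2,4-dimethyl-6-oxooxan-2-yl]acetic acid
Conditions: CF3CO2H/CH2Cl2 (1:4), 0 °C to rt; evaporation from toluene
Reagents that add atoms: none
Why: Acidolysis of a tert-butyl ester by alkyl–oxygen cleavage through the tert-butyl cation: the ring C6–O1 bond is also tertiary but is flanked by two electron-poor methylene groups and should ionise far more slowly, so the lactone and both stereocentres are expected to survive.

Step 6
Reactants: 9 2-[(2S,4R)-4-hydroxy-2,4-dimethyl-6-oxooxan-2-yl]acetic acid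
Product: 10 (4R,6R)-4-hydroxy-6-(2-hydroxyethyl)-4,6-dimethyloxan-2-one
Conditions: BH3·SMe2 (2.5 equiv), THF, 0 °C to rt; MeOH quench, evaporation
Reagents that add atoms: none
Why: Chemoselective borane reduction of a carboxylic acid: the acid is reduced through its acyloxyborane far faster than the lactone carbonyl reacts, and the borate formed at the tertiary hydroxyl is cleaved by methanol; no stereocentre is touched (the change of the C6 descriptor is a priority effect only).

Step 7
Reactants: 10 (4R,6R)-4-hydroxy-6-(2-hydroxyethyl)-4,6-dimethyloxan-2-one
Product: 11 (4R,6S)-4-hydroxy-6-(2-iodoethyl)-4,6-dimethyloxan-2-one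
Conditions: I2, PPh3, imidazole, CH2Cl2, 0 °C to rt
Reagents that add atoms: iodine, II
Why: Appel-type iodination: only the primary alcohol forms an alkoxyphosphonium ion that iodide can displace by SN2, the tertiary alcohol being too hindered, and the trans arrangement of the C4 hydroxyl and the iodoethyl arm rules out closure to a cyclic ether.

Step 8
Reactants: 12 non-8-yn-1-ol
Product: 13 9-bromonon-1-yne
Conditions: CBr4, PPh3, CH2Cl2, 0 °C
Reagents that add atoms: carbon tetrabromide, BrC(Br)(Br)Br
Why: Appel bromination: bromide displaces the alkoxyphosphonium ion of the primary alcohol by SN2, and the terminal alkyne is inert to the reagent.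

Step 9
Reactants: 13 9-bromonon-1-yne; 14 benzyl bromide
Product: 17 [(2E)-10-bromodec-2-en-1-yl]benzene, via alkenylzirconocene chloride 15 (not isolated), via alkenylzinc chloride 16 (not isolated)
Conditions: Cp2Zr(H)Cl (1.2 equiv), THF, rt; ZnCl2 (1.2 equiv); then 14, Pd(PPh3)4 (5 mol %), THF, rt
Reagents that add atoms: none
Why: Hydrozirconation followed by Negishi cross-coupling: syn addition of Zr–H across the terminal alkyne places the metal on the terminal carbon and fixes the E geometry, which is retained through transmetalation to zinc and the coupling, while zerovalent palladium inserts into the benzylic C–Br bond far faster than into the primary alkyl bromide.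

Step 10
Reactants: 11 (4R,6S)-4-hydroxy-6-(2-iodoethyl)-4,6-dimethyloxan-2-one; 17 [(2E)-10-bromodec-2-en-1-yl]benzene
Product: 19 trisphaerolide A, via Grignard reagent 18 (not isolated)
Conditions: 17 (2.5 equiv), Mg turnings, THF, 40 °C; the solution is then added slowly to 11 and Li2CuCl4 (5 mol %) in THF at −40 °C, warming to 0 °C; aq. NH4Cl
Reagents that add atoms: none
Why: Kochi-type copper-catalysed sp3–sp3 cross-coupling: the organocopper species formed from 18 and catalytic Li2CuCl4 displaces the primary iodide at low temperature much faster than the Grignard reagent adds to the lactone, one equivalent of 18 being consumed by the tertiary hydroxyl, whose magnesium alkoxide cannot reach C8 because it lies trans to the iodoethyl arm.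

**Compound list**

1 | tert-butyl acetoacetate (tert-butyl 3-oxobutanoate) | CC(=O)CC(=O)OC(C)(C)C | starting material
2 | allyl bromide (3-bromoprop-1-ene) | C=CCBr | starting material
3 | tert-butyl 3-hydroxy-3-methylhex-5-enoate (racemic) | C=CCC(C)(O)CC(=O)OC(C)(C)C | intermediate
4 | tert-butyl 3-hydroxy-3-methyl-5-oxohexanoate (racemic) | CC(=O)CC(C)(O)CC(=O)OC(C)(C)C | intermediate
5 | tert-butyl acetate | CC(=O)OC(C)(C)C | starting material
6 | lithium 1-tert-butoxyethenolate | C=C(O[Li])OC(C)(C)C | intermediate
7 | di-tert-butyl (3R,5S)-3,5-dihydroxy-3,5-dimethylheptanedioate (meso) | CC(C)(C)OC(=O)C[C@](C)(O)C[C@](C)(O)CC(=O)OC(C)(C)C | intermediate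
8 | tert-butyl 2-[(2S,4R)-4-hydroxy-2,4-dimethyl-6-oxooxan-2-yl]acetate | C[C@]1(O)CC(=O)O[C@](C)(CC(=O)OC(C)(C)C)C1 | intermediate
9 | 2-[(2S,4R)-4-hydroxy-2,4-dimethyl-6-oxooxan-2-yl]acetic acid | C[C@]1(O)CC(=O)O[C@](C)(CC(=O)O)C1 | intermediate
10 | (4R,6R)-4-hydroxy-6-(2-hydroxyethyl)-4,6-dimethyloxan-2-one | C[C@]1(O)CC(=O)O[C@](C)(CCO)C1 | intermediate
11 | (4R,6S)-4-hydroxy-6-(2-iodoethyl)-4,6-dimethyloxan-2-one | C[C@]1(O)CC(=O)O[C@](C)(CCI)C1 | intermediate
12 | non-8-yn-1-ol | C#CCCCCCCCO | starting material
13 | 9-bromonon-1-yne | C#CCCCCCCCBr | intermediate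
14 | benzyl bromide | BrCc1ccccc1 | starting material
15 | [(1E)-9-bromonon-1-en-1-yl]chlorobis(cyclopentadienyl)zirconium | BrCCCCCCC/C=C/[Zr+2]Cl.c1cc[cH-]c1.c1cc[cH-]c1 | intermediate
16 | [(1E)-9-bromonon-1-en-1-yl]zinc chloride | BrCCCCCCC/C=C/[Zn]Cl | intermediate
17 | [(2E)-10-bromodec-2-en-1-yl]benzene | BrCCCCCCC/C=C/Cc1ccccc1 | intermediate
18 | [(8E)-10-phenyldec-8-en-1-yl]magnesium bromide | Br[Mg]CCCCCCC/C=C/Cc1ccccc1 | intermediate
19 | trisphaerolide A, (4R,6R)-4-hydroxy-4,6-dimethyl-6-[(10E)-12-phenyldodec-10-en-1-yl]oxan-2-one | C[C@]1(O)CC(=O)O[C@](C)(CCCCCCCCC/C=C/Cc2ccccc2)C1 | target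

**Step count and risks**

Total step count: 10. Longest linear sequence: 8 steps (steps 1–7 and 10); the side-chain branch (steps 8 and 9) joins in step 10.

Steps most likely to fail:

1. Step 4 (Proposed new method). The catalyst may discriminate poorly between the two enantiotopic hydroxyl/ester pairs, or acyl transfer to a tertiary hydroxyl may be so slow that acid-catalysed dehydration competes. Fallback with known chemistry, setting out from 7: trifluoroacetic acid in CH2Cl2 cleaves both tert-butyl esters and closes the lactone without selection, giving racemic 2-[(2RS,4SR)-4-hydroxy-2,4-dimethyl-6-oxooxan-2-yl]acetic acid F1 (only the trans mono-lactone can form from the meso diacid). Classical resolution by crystallisation with one enantiomer of 1-phenylethylamine should give 1-phenylethylammonium 2-[(2S,4R)-4-hydroxy-2,4-dimethyl-6-oxooxan-2-yl]acetate F2; the amine enantiomer used is the one whose salt with the (2S,4R)-acid crystallises. Acidification with dilute HCl and extraction returns the route at 9.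

2. Step 3. The lithium alkoxide of the β-hydroxy ketone may fragment by retro-aldol cleavage, or the ketone may be enolised, before the enolate adds; the two diastereomers may also be hard to separate. Fallback, setting out from 4: the tertiary hydroxyl is capped with chlorotrimethylsilane and imidazole in DMF to give racemic tert-butyl 3-methyl-5-oxo-3-[(trimethylsilyl)oxy]hexanoate F3, which has no alkoxide to fragment. A Reformatsky reaction with tert-butyl bromoacetate and zinc dust in THF then gives di-tert-butyl (3R*,5S*)-3-hydroxy-3,5-dimethyl-5-[(trimethylsilyl)oxy]heptanedioate F4 together with its diastereomer; the two are separated at this stage, where the single silyl ether should widen the polarity gap, or after cleavage. Citric acid in methanol at 0 °C removes the silyl group and returns the route at 7.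

3. Step 10. The Grignard reagent may add to the lactone carbonyl, or the iodide may be reduced or eliminated, faster than the copper-catalysed substitution takes place. Fallback, setting out from 11 and 17: silylation of 11 with chlorotrimethylsilane and imidazole gives (4R,6S)-6-(2-iodoethyl)-4,6-dimethyl-4-[(trimethylsilyl)oxy]oxan-2-one F5. Bromide 17 is converted with iodine-activated zinc dust in N,N-dimethylacetamide at 80 °C into [(8E)-10-phenyldec-8-en-1-yl]zinc bromide F6, a nucleophile that does not add to lactones. A Negishi alkyl–alkyl coupling (Pd2(dba)3, tricyclopentylphosphine, N-methylimidazole, THF/NMP, 80 °C) joins the two to (4R,6R)-4,6-dimethyl-6-[(10E)-12-phenyldodec-10-en-1-yl]-4-[(trimethylsilyl)oxy]oxan-2-one F7, and dilute HCl in THF removes the silyl ether to reach 19.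

**Further compounds**

F1 | step 4 | racemic 2-[(2RS,4SR)-4-hydroxy-2,4-dimethyl-6-oxooxan-2-yl]acetic acid (one enantiomer drawn) | C[C@]1(O)CC(=O)O[C@](C)(CC(=O)O)C1
F2 | step 4 | 1-phenylethylammonium 2-[(2S,4R)-4-hydroxy-2,4-dimethyl-6-oxooxan-2-yl]acetate (one amine enantiomer, its stereocentre left unspecified in the SMILES) | C[C@]1(O)CC(=O)O[C@](C)(CC(=O)[O-])C1.CC([NH3+])c1ccccc1
F3 | step 3 | tert-butyl 3-methyl-5-oxo-3-[(trimethylsilyl)oxy]hexanoate (racemic) | CC(=O)CC(C)(O[Si](C)(C)C)CC(=O)OC(C)(C)C
F4 | step 3 | di-tert-butyl (3R*,5S*)-3-hydroxy-3,5-dimethyl-5-[(trimethylsilyl)oxy]heptanedioate (racemic, one enantiomer drawn) | CC(C)(C)OC(=O)C[C@](C)(O)C[C@](C)(O[Si](C)(C)C)CC(=O)OC(C)(C)C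
F5 | step 10 | (4R,6S)-6-(2-iodoethyl)-4,6-dimethyl-4-[(trimethylsilyl)oxy]oxan-2-one | C[C@]1(O[Si](C)(C)C)CC(=O)O[C@](C)(CCI)C1
F6 | step 10 | [(8E)-10-phenyldec-8-en-1-yl]zinc bromide | Br[Zn]CCCCCCC/C=C/Cc1ccccc1
F7 | step 10 | (4R,6R)-4,6-dimethyl-6-[(10E)-12-phenyldodec-10-en-1-yl]-4-[(trimethylsilyl)oxy]oxan-2-one | C[C@]1(O[Si](C)(C)C)CC(=O)O[C@](C)(CCCCCCCCC/C=C/Cc2ccccc2)C1
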